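A direct plan would build the chlorinated isoflavone first by the deoxybenzoin route (bromoaryl chromone A1), attach the second ring B by a copper-mediated ether synthesis with a hydroxybenzaldehyde, convert the formyl group by reduction and bromination into benzylic bromide A2, extend A2 by a carbonylative aryl coupling, demethylate to tetraphenol A3 and close the second pyranone with a one-carbon electrophile. Its weakest steps would be the carbonylative benzyl–aryl ketone synthesis (CO insertion would have to outrun direct coupling of a labile benzyl bromide), the aldehyde–alcohol–bromide relay (two steps, no gain in complexity) and the last pyranone closure on A3 (four free phenols would compete for the electrophile).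

The route rests on the C3–C1' bonds of both isoflavone units, made by 1,2-aryl migration in an ether-linked bis(2'-hydroxychalcone) whose rings B come from two benzaldehydes. Each ring B carries an oxygen para to C1' (the 4'-methoxy group of unit A, the ether oxygen at C4' of unit B); this makes both rings good migrating groups and lets a para formyl group activate the SNAr that forms the diaryl ether. One operation with Tl(NO3)3 and acid shifts both aryl groups and closes both pyranones at O1–C2, the former formyl carbons becoming C2. No carbon monoxide coupling, no benzylic redox relay and no one-carbon ring closure on a free polyphenol is needed.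

Key step: step 5

Remark: unit A is the chlorine-free 7-hydroxyisoflavone half and unit B the 8-chloro half; primed locants are those of ring B of each unit, and Cα and Cβ are the enone carbons of a chalcone. The target is achiral, so no stereocentre has to be set.

Step 1
Reactants: 1 paeonol (1-(2-hydroxy-4-methoxyphenyl)ethanone); 2 isovanillin (3-hydroxy-4-methoxybenzaldehyde)
Product: 3 (E)-1-(2-hydroxy-4-methoxyphenyl)-3-(3-hydroxy-4-methoxyphenyl)prop-2-en-1-one
Conditions: KOH (50% aq.), EtOH, rt; then aq. HCl
Reagents that add atoms: none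
Why: Claisen–Schmidt condensation, in which the enolate of 1 adds to the aldehyde of 2 (its phenoxide is meta to the formyl group and barely deactivates it) and E1cB loss of water under thermodynamic control gives only the E enone.

Step 2
Reactants: 3 (E)-1-(2-hydroxy-4-methoxyphenyl)-3-(3-hydroxy-4-methoxyphenyl)prop-2-en-1-one; 4 4-fluorobenzaldehyde
Product: 5 4-[5-[(E)-3-(2-hydroxy-4-methoxyphenyl)-3-oxoprop-1-enyl]-2-methoxyphenoxy]benzaldehyde
Conditions: K2CO3, DMF, 90 °C, N2
Reagents that add atoms: none
Why: SNAr (addition–elimination through a Meisenheimer complex stabilised by the para formyl group) by the free 3-phenoxide, which should be far more nucleophilic than the carbonyl-chelated 2'-phenoxide; any flavanone that the base forms reversibly from the 2'-phenoxide should be reopened by the KOH of step 4.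

Step 3
Reactants: 6 2-chloro-1,3-dimethoxybenzene; 7 acetyl chloride
Product: 9 1-(3-chloro-2-hydroxy-4-methoxyphenyl)ethanone, via 1-(3-chloro-2,4-dimethoxyphenyl)ethanone 8 (not isolated)
Conditions: AlCl3 (2.5 equiv), CH2Cl2, 0 °C → reflux; aq. HCl
Reagents that add atoms: none
Why: Friedel–Crafts acylation can only occur at the equivalent C4/C6 positions (para to one methoxy group, ortho to the other), which fixes chlorine between the two oxygens, and the excess AlCl3 chelated by the new carbonyl should then cleave only the ortho methoxy group by chloride attack on its methyl carbon (chelation-controlled ether cleavage).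

Step 4
Reactants: 5 4-[5-[(E)-3-(2-hydroxy-4-methoxyphenyl)-3-oxoprop-1-enyl]-2-methoxyphenoxy]benzaldehyde; 9 1-(3-chloro-2-hydroxy-4-methoxyphenyl)ethanone
Product: 10 (E)-1-(3-chloro-2-hydroxy-4-methoxyphenyl)-3-[4-[5-[(E)-3-(2-hydroxy-4-methoxyphenyl)-3-oxoprop-1-enyl]-2-methoxyphenoxy]phenyl]prop-2-en-1-one
Conditions: KOH (50% aq.), EtOH/THF, rt; then aq. HCl
Reagents that add atoms: none
Why: Claisen–Schmidt condensation of the enolate of 9 with the only aldehyde present; the enone already in 5 should be a poor Michael acceptor here because its own 2'-phenoxide is conjugated with the carbonyl, and dehydration again gives the E alkene.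

Step 5
Reactants: 10 (E)-1-(3-chloro-2-hydroxy-4-methoxyphenyl)-3-[4-[5-[(E)-3-(2-hydroxy-4-methoxyphenyl)-3-oxoprop-1-enyl]-2-methoxyphenoxy]phenyl]prop-2-en-1-one
Product: 12 8-chloro-7-methoxy-3-[4-[2-methoxy-5-(7-methoxy-4-oxochromen-3-yl)phenoxy]phenyl]chromen-4-one, via bis(β-keto dimethyl acetal) 11 (not isolated)
Conditions: Tl(NO3)3·3H2O (2.4 equiv), MeOH/HC(OMe)3/CH2Cl2, rt; then 10% aq. HCl, 60 °C
Reagents that add atoms: none
Why: Tl(NO3)3 adds to each enone C=C together with methanol (oxythallation, thallium on Cα and OMe on the benzylic Cβ), and heterolysis of the weak C–Tl bond with loss of monovalent thallium is assisted by a 1,2-shift of the ring-B aryl group from Cβ to Cα through a phenonium ion, which leaves an oxocarbenium ion at Cβ that methanol traps as the dimethyl acetal of 11. This is the oxidative rearrangement of 2'-hydroxychalcones to isoflavones by trivalent thallium nitrate, a known reaction type that is run here on both enones of one substrate. On acidification each chelated 2'-hydroxyl should attack the oxocarbenium ion regenerated from its acetal (6-exo-trig closure of O1–C2), and loss of methanol gives the aromatic pyranone, so that two C3–C1' bonds and two O1–C2 bonds result from one operation. No stereocentre remains, because the two α-carbons of 11 form without control and become the sp2 C3 atoms. The step needs aryl migration to beat attack of the 2'-hydroxyl on the thallated carbon (aurone formation) and simple solvent addition; the para oxygen on each migrating ring (4'-OMe in unit A, the aryloxy oxygen in unit B) should secure this by stabilising the phenonium ion, while the acyl-deactivated rings A and the C–Cl bond are inert to the oxidant.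

Step 6
Reactants: 12 8-chloro-7-methoxy-3-[4-[2-methoxy-5-(7-methoxy-4-oxochromen-3-yl)phenoxy]phenyl]chromen-4-one
Product: 13 Bisoflavolin K (8-chloro-7-hydroxy-3-[4-[2-hydroxy-5-(7-hydroxy-4-oxochromen-3-yl)phenoxy]phenyl]chromen-4-one)
Conditions: BBr3 (12 equiv), CH2Cl2, −78 °C → rt; then MeOH, H2O
Reagents that add atoms: none
Why: BBr3 ether cleavage, in which bromide attacks the methyl carbon of each boron-complexed aryl methyl ether, whereas the diaryl ether (no SN2-capable carbon), the aryl chloride and both pyranones persist, and methanolysis and hydrolysis of the borates free the three phenols.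

Compound list
1 | paeonol, 1-(2-hydroxy-4-methoxyphenyl)ethanone | CC(=O)c1ccc(OC)cc1O | starting material
2 | isovanillin, 3-hydroxy-4-methoxybenzaldehyde | COc1ccc(C=O)cc1O | starting material
3 | (E)-1-(2-hydroxy-4-methoxyphenyl)-3-(3-hydroxy-4-methoxyphenyl)prop-2-en-1-one | COc1ccc(C(=O)/C=C/c2ccc(OC)c(O)c2)c(O)c1 | intermediate
4 | 4-fluorobenzaldehyde | O=Cc1ccc(F)cc1 | starting material
5 | 4-[5-[(E)-3-(2-hydroxy-4-methoxyphenyl)-3-oxoprop-1-enyl]-2-methoxyphenoxy]benzaldehyde | COc1ccc(C(=O)/C=C/c2ccc(OC)c(Oc3ccc(C=O)cc3)c2)c(O)c1 | intermediate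
6 | 2-chloro-1,3-dimethoxybenzene | COc1cccc(OC)c1Cl | starting material
7 | acetyl chloride | CC(Cl)=O | starting material
8 | 1-(3-chloro-2,4-dimethoxyphenyl)ethanone | CC(=O)c1ccc(OC)c(Cl)c1OC | intermediate
9 | 1-(3-chloro-2-hydroxy-4-methoxyphenyl)ethanone | CC(=O)c1ccc(OC)c(Cl)c1O | intermediate
10 | (E)-1-(3-chloro-2-hydroxy-4-methoxyphenyl)-3-[4-[5-[(E)-3-(2-hydroxy-4-methoxyphenyl)-3-oxoprop-1-enyl]-2-methoxyphenoxy]phenyl]prop-2-en-1-one | COc1ccc(C(=O)/C=C/c2ccc(OC)c(Oc3ccc(/C=C/C(=O)c4ccc(OC)c(Cl)c4O)cc3)c2)c(O)c1 | intermediate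
11 | 1-(3-chloro-2-hydroxy-4-methoxyphenyl)-2-[4-[5-[1-(2-hydroxy-4-methoxyphenyl)-3,3-dimethoxy-1-oxopropan-2-yl]-2-methoxyphenoxy]phenyl]-3,3-dimethoxypropan-1-one (both α-carbons stereogenic, mixture of diastereomers, drawn without configuration) | COc1ccc(C(=O)C(C(OC)OC)c2ccc(OC)c(Oc3ccc(C(C(OC)OC)C(=O)c4ccc(OC)c(Cl)c4O)cc3)c2)c(O)c1 | intermediate
12 | 8-chloro-7-methoxy-3-[4-[2-methoxy-5-(7-methoxy-4-oxochromen-3-yl)phenoxy]phenyl]chromen-4-one | O=c1c(-c2ccc(OC)c(Oc3ccc(-c4coc5c(Cl)c(OC)ccc5c4=O)cc3)c2)coc2cc(OC)ccc12 | intermediate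
13 | Bisoflavolin K, 8-chloro-7-hydroxy-3-[4-[2-hydroxy-5-(7-hydroxy-4-oxochromen-3-yl)phenoxy]phenyl]chromen-4-one (achiral) | O=c1c(-c2ccc(O)c(Oc3ccc(-c4coc5c(Cl)c(O)ccc5c4=O)cc3)c2)coc2cc(O)ccc12 | target

Total step count: 6. Longest linear sequence: 5 (steps 1, 2, 4, 5, 6).

Steps most likely to fail

Step 5. The aryl shift could stall on the less electron-rich aryloxyphenyl ring of unit B. The 2'-hydroxyl could also capture the thallated carbon (aurone formation), and partial conversion would leave material rearranged on one side only. The fallback sets out from 10 and closes the pyranone rings before the migration. Oxa-Michael addition of both 2'-hydroxyls to the enones (NaOAc, EtOH, reflux) would give the bis-flavanone 8-chloro-7-methoxy-2-[4-[2-methoxy-5-(7-methoxy-4-oxochroman-2-yl)phenoxy]phenyl]chroman-4-one F1 as a mixture of diastereomers. The oxidative 2,3-aryl migration of flavanones with the trivalent iodine reagent PhI(OH)OTs (MeCN, reflux) would then follow: iodanylation of the enol at C3, aryl shift from C2 to C3 assisted by the ring oxygen, and loss of a proton. The fallback comes back to the route at 12.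

Step 2. The chelated 2'-phenoxide could be arylated as well, or the base could close it onto the enone and give chalcone–flavanone mixtures that are hard to purify. The fallback sets out from 2 and builds the diaryl ether before any enone exists. Acetalisation with ethylene glycol (TsOH, toluene, azeotropic removal of water) would give 5-(1,3-dioxolan-2-yl)-2-methoxyphenol F2. SNAr with 4 (K2CO3, DMF, 100 °C) would give 4-[5-(1,3-dioxolan-2-yl)-2-methoxyphenoxy]benzaldehyde F3. Claisen–Schmidt condensation with 9 (KOH, EtOH) would give (E)-1-(3-chloro-2-hydroxy-4-methoxyphenyl)-3-[4-[5-(1,3-dioxolan-2-yl)-2-methoxyphenoxy]phenyl]prop-2-en-1-one F4. Hydrolysis of the acetal (aq. HCl, THF) would give 3-[4-[(E)-3-(3-chloro-2-hydroxy-4-methoxyphenyl)-3-oxoprop-1-enyl]phenoxy]-4-methoxybenzaldehyde F5. A second Claisen–Schmidt condensation with 1 would come back to the route at 10.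

Step 4. The dianion of 9 could react slowly, its enolate could add to the enone already present in 5, and poorly soluble phenoxide salts could stop the condensation. The fallback sets out from 8, isolated when step 3 is stopped after the acylation (AlCl3 1.1 equiv, 0 °C), and from 5. Condensation of the non-phenolic ketone 8 (NaOH, EtOH/THF) would give (E)-1-(3-chloro-2,4-dimethoxyphenyl)-3-[4-[5-[(E)-3-(2-hydroxy-4-methoxyphenyl)-3-oxoprop-1-enyl]-2-methoxyphenoxy]phenyl]prop-2-en-1-one F6. Chelation-controlled cleavage of the methoxy group ortho to the carbonyl with BCl3 (CH2Cl2, −78 → 0 °C) would come back to the route at 10.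

Further compounds
F1 | step 5 | 8-chloro-7-methoxy-2-[4-[2-methoxy-5-(7-methoxy-4-oxochroman-2-yl)phenoxy]phenyl]chroman-4-one (mixture of diastereomers, drawn without configuration) | COc1ccc2C(=O)CC(c3ccc(OC)c(Oc4ccc(C5CC(=O)c6ccc(OC)c(Cl)c6O5)cc4)c3)Oc2c1
F2 | step 2 | 5-(1,3-dioxolan-2-yl)-2-methoxyphenol | COc1ccc(C2OCCO2)cc1O
F3 | step 2 | 4-[5-(1,3-dioxolan-2-yl)-2-methoxyphenoxy]benzaldehyde | COc1ccc(C2OCCO2)cc1Oc1ccc(C=O)cc1
F4 | step 2 | (E)-1-(3-chloro-2-hydroxy-4-methoxyphenyl)-3-[4-[5-(1,3-dioxolan-2-yl)-2-methoxyphenoxy]phenyl]prop-2-en-1-one | COc1ccc(C2OCCO2)cc1Oc1ccc(/C=C/C(=O)c2ccc(OC)c(Cl)c2O)cc1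
F5 | step 2 | 3-[4-[(E)-3-(3-chloro-2-hydroxy-4-methoxyphenyl)-3-oxoprop-1-enyl]phenoxy]-4-methoxybenzaldehyde | COc1ccc(C=O)cc1Oc1ccc(/C=C/C(=O)c2ccc(OC)c(Cl)c2O)cc1
F6 | step 4 | (E)-1-(3-chloro-2,4-dimethoxyphenyl)-3-[4-[5-[(E)-3-(2-hydroxy-4-methoxyphenyl)-3-oxoprop-1-enyl]-2-methoxyphenoxy]phenyl]prop-2-en-1-one | COc1ccc(C(=O)/C=C/c2ccc(OC)c(Oc3ccc(/C=C/C(=O)c4ccc(OC)c(Cl)c4OC)cc3)c2)c(O)c1
A1 | direct plan | 3-(4-bromophenyl)-8-chloro-7-methoxychromen-4-one | O=c1c(-c2ccc(Br)cc2)coc2c(Cl)c(OC)ccc12
A2 | direct plan | 3-[4-[5-(bromomethyl)-2-methoxyphenoxy]phenyl]-8-chloro-7-methoxychromen-4-one | BrCc1ccc(OC)c(Oc2ccc(-c3coc4c(Cl)c(OC)ccc4c3=O)cc2)c1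
A3 | direct plan | 8-chloro-3-[4-[5-[2-(2,4-dihydroxyphenyl)-2-oxoethyl]-2-hydroxyphenoxy]phenyl]-7-hydroxychromen-4-one | Oc1ccc(C(=O)Cc2ccc(O)c(Oc3ccc(-c4coc5c(Cl)c(O)ccc5c4=O)cc3)c2)c(O)c1
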